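**Retrosynthetic overview**
Numbering used: ester carbon C1, ring carbons C3–C6, side chain C7–C14 (ethyl on C8, methyl on C10).
1. Last cut, C6–C7: a copper-catalysed coupling of a side-chain alkylzinc with the peroxycarbenium ion from a 6-methoxy-1,2-dioxane (fragment A); this union also sets C6.
2. The only ring, the 1,2-dioxane, is closed earlier inside fragment A: methanolic ozonolysis of a 1,1-disubstituted alkene gives a hydroperoxyketal that displaces a C3 mesylate with inversion; the ester arm is carried as a propargyl group.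
3. C4 comes from a Zr-catalysed carboalumination of a skipped diene; C3 from a catalytic asymmetric propargylation of the derived aldehyde.
4. Fragment B (side-chain iodide): Cu-catalysed conjugate addition sets C10, then methylenation and a second Zr-catalysed ethylalumination set C8.

Assumption: solutions of butylmagnesium bromide and Et3Al, the chiral catalysts and ligands, and allenylboronic acid pinacol ester are taken as commercial reagents; the methoxy-bearing ketal carbon of fragment A is carried as a mixture of epimers because it becomes planar in the last step.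

**Fragment A (ring fragment)**

Step 1
Reactants: 1 2-bromobut-1-ene; 2 3-bromoprop-1-ene (allyl bromide)
Product: 4 2-ethylpenta-1,4-diene, via but-1-en-2-ylmagnesium bromide 3 (not isolated)
Conditions: 1, Mg, THF, 40 °C; then 2, CuI (5 mol %), −10 °C → rt; fractional distillation
Reagents that add atoms: none
Why: Copper-catalysed Grignard–allyl bromide coupling; SN2 and SN2′ attack on the unsubstituted allyl unit give the same skipped diene and no stereocentre is formed.

Step 2
Reactants: 4 2-ethylpenta-1,4-diene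
Product: 6 (2S)-2-ethyl-4-methylidenehexan-1-ol, via diethyl[(2S)-2-ethyl-4-methylidenehexyl]alumane 5 (not isolated)
Conditions: Et3Al, (+)-(NMI)2ZrCl2 (5 mol %; NMI = 1-neomenthylindenyl), CH2Cl2, 0 °C → rt; then O2, 0 °C; aq. NaOH
Reagents that add atoms: triethylaluminium CC[Al](CC)CC; dioxygen O=O
Why: Zirconium-catalysed asymmetric carboalumination (ZACA) adds Et–Al only across the monosubstituted alkene (the 1,1-disubstituted one is inert); the (+)-catalyst (the (−)-catalyst gives the R series) sets C4 as S in about 90 % ee, and O2 oxidises the C–Al bond without touching that centre.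

Step 3
Reactants: 6 (2S)-2-ethyl-4-methylidenehexan-1-ol
Product: 7 (2S)-2-ethyl-4-methylidenehexanal
Conditions: TEMPO (10 mol %), PhI(OAc)2, CH2Cl2, 0 °C → rt; used at once
Reagents that add atoms: none
Why: Nitroxyl-catalysed oxidation of a primary alcohol stops at the aldehyde under non-basic conditions, so the α-stereocentre is not epimerised.

Step 4
Reactants: 7 (2S)-2-ethyl-4-methylidenehexanal
Product: 8 (4R,5S)-5-ethyl-7-methylidenenon-1-yn-4-ol
Conditions: allenylboronic acid pinacol ester, (R)-TRIP (10 mol %), 4 Å MS, toluene, −20 °C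
Reagents that add atoms: 4,4,5,5-tetramethyl-2-(propa-1,2-dien-1-yl)-1,3,2-dioxaborolane C=C=CB1OC(C)(C)C(C)(C)O1
Why: Chiral phosphoric acid-catalysed propargylboration through a closed six-membered SE2′ transition state; the (R)-catalyst controls the carbonyl face to give the 4R carbinol (anti to the C5 ethyl), and chromatography removes the minor diastereomers, which also upgrades the ee of step 2.

Step 5
Reactants: 8 (4R,5S)-5-ethyl-7-methylidenenon-1-yn-4-ol
Product: 9 (4R,5S)-5-ethyl-7-methylidenenon-1-yn-4-yl methanesulfonate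
Conditions: MsCl, Et3N, CH2Cl2, 0 °C
Reagents that add atoms: methanesulfonyl chloride CS(=O)(=O)Cl
Why: Mesylation forms an O–S bond only, so the carbinol configuration is retained and a leaving group is in place for the invertive ring closure.

Step 6
Reactants: 9 (4R,5S)-5-ethyl-7-methylidenenon-1-yn-4-yl methanesulfonate
Product: 10 (4R,5S)-5-ethyl-7-hydroperoxy-7-methoxynon-1-yn-4-yl methanesulfonate (both C7 epimers)
Conditions: O3, CH2Cl2/MeOH (5:1), NaHCO3, −78 °C, Sudan Red 7B end point; no reductant
Reagents that add atoms: ozone [O-][O+]=O; methanol CO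
Why: Criegee ozonolysis in methanol: the 1,1-disubstituted alkene cleaves to formaldehyde and the ketone oxide, which methanol traps as the hydroperoxyketal; the alkyne reacts far more slowly and the dye end point prevents over-ozonolysis; the new ketal centre is irrelevant.

Step 7
Reactants: 10 (4R,5S)-5-ethyl-7-hydroperoxy-7-methoxynon-1-yn-4-yl methanesulfonate
Product: 11 (3S,4S)-4,6-diethyl-6-methoxy-3-(prop-2-yn-1-yl)-1,2-dioxane (both C6 epimers)
Conditions: KOt-Bu (1.1 equiv), 18-crown-6, toluene, 0 °C
Reagents that add atoms: none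
Why: Intramolecular peroxide alkylation (6-exo-tet SN2): the hydroperoxide anion displaces the secondary mesylate with inversion, turning the 4R carbinol into the 3S ring carbon cis to the C4 ethyl.

Step 8
Reactants: 11 (3S,4S)-4,6-diethyl-6-methoxy-3-(prop-2-yn-1-yl)-1,2-dioxane
Product: 13 methyl 2-[(3S,4S)-4,6-diethyl-6-methoxy-1,2-dioxan-3-yl]acetate, via 2-[(3S,4S)-4,6-diethyl-6-methoxy-1,2-dioxan-3-yl]acetic acid 12 (not isolated)
Conditions: RuCl3·xH2O (3 mol %), NaIO4, NaHCO3, CCl4/MeCN/H2O, 0 °C → rt; then TMSCHN2, PhMe/MeOH, 0 °C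
Reagents that add atoms: sodium periodate [Na+].[O-]I(=O)(=O)=O; water O; trimethylsilyldiazomethane C[Si](C)(C)C=[N+]=[N-]
Why: RuO4 generated in situ cleaves the terminal alkyne to the acid with one carbon fewer, and diazoalkane esterification needs neither acid nor base, so the buffered sequence spares the peroxyketal and the O–O bond.

**Fragment B (side chain)**

Step 9
Reactants: 14 methyl (E)-but-2-enoate; 15 butylmagnesium bromide
Product: 16 methyl (3S)-3-methylheptanoate
Conditions: CuBr·SMe2 (1 mol %), Josiphos (1.2 mol %; the antipode that gives the 3S ester), t-BuOMe, −75 °C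
Reagents that add atoms: none
Why: Copper-catalysed asymmetric conjugate addition of a Grignard reagent to an enoate; the ferrocenyl diphosphine–copper complex selects the enoate face and sets C10 (3S here, at least 90 % ee).

Step 10
Reactants: 16 methyl (3S)-3-methylheptanoate
Product: 17 (3S)-3-methylheptanal
Conditions: i-Bu2AlH (1.05 equiv), CH2Cl2, −78 °C; Rochelle salt
Reagents that add atoms: none
Why: Partial ester reduction: the tetrahedral aluminium hemiacetal survives at −78 °C until work-up, and the β-stereocentre is untouched.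

Step 11
Reactants: 17 (3S)-3-methylheptanal
Product: 18 (4S)-4-methyloct-1-ene
Conditions: MePPh3Br, KOt-Bu, THF, 0 °C → rt
Reagents that add atoms: methyltriphenylphosphonium bromide C[P+](c1ccccc1)(c1ccccc1)c1ccccc1.[Br-]
Why: Wittig methylenation of the aldehyde; no stereocentre is affected.

Step 12
Reactants: 18 (4S)-4-methyloct-1-ene
Product: 20 (2S,4S)-2-ethyl-4-methyloctan-1-ol, via diethyl[(2S,4S)-2-ethyl-4-methyloctyl]alumane 19 (not isolated)
Conditions: Et3Al, (+)-(NMI)2ZrCl2 (5 mol %), CH2Cl2, 0 °C → rt; then O2, 0 °C; aq. NaOH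
Reagents that add atoms: triethylaluminium CC[Al](CC)CC; dioxygen O=O
Why: Second ZACA reaction: the same (+)-catalyst delivers ethyl to the same alkene face and sets C8 as S under catalyst control (about 95:5), the minor diastereomer being removed at the alcohol stage.

Step 13
Reactants: 20 (2S,4S)-2-ethyl-4-methyloctan-1-ol
Product: 21 (2S,4S)-2-ethyl-1-iodo-4-methyloctane
Conditions: I2, PPh3, imidazole, CH2Cl2, 0 °C → rt
Reagents that add atoms: iodine II
Why: Appel-type iodination, an SN2 displacement at the primary CH2 that leaves both stereocentres untouched.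

**Union**

Step 14
Reactants: 13 methyl 2-[(3S,4S)-4,6-diethyl-6-methoxy-1,2-dioxan-3-yl]acetate; 21 (2S,4S)-2-ethyl-1-iodo-4-methyloctane
Product: 23 methyl 2-[(3S,4S,6S)-4,6-diethyl-6-[(2S,4S)-2-ethyl-4-methyloctyl]-1,2-dioxan-3-yl]acetate, via [(2S,4S)-2-ethyl-4-methyloctyl]zinc iodide 22 (not isolated)
Conditions: 21, Zn dust (activated), THF, 45 °C; then 13, CuBr·SMe2 (10 mol %), TMSOTf (1.3 equiv), CH2Cl2, −78 → −40 °C
Reagents that add atoms: none
Why: Proposed new method: monovalent-copper-catalysed C(sp3)–C(sp3) coupling of an alkylzinc iodide with a cyclic peroxyketal — TMSOTf ionises the exocyclic methoxy group to a six-membered peroxycarbenium ion, 22 transmetalates to a soft alkylcopper that attacks carbon and not the O–O bond, and the alkyl group enters axially on the half-chair that keeps the C4 ethyl pseudo-equatorial (chair-like transition state, no syn-axial contact, opposite face to the axial C3 arm), so the chain ends axial and the C6 ethyl equatorial, i.e. 6S, from both ketal epimers of 13; the closest known reactions are Lewis acid allylation of 3-alkoxy-1,2-dioxolanes and -dioxanes through peroxycarbenium ions, axial dialkylzinc/TMSOTf alkylation of 4-acetoxy-1,3-dioxanes, and copper-catalysed additions of organozinc reagents to oxocarbenium ions.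

**Compound list**
1 | 2-bromobut-1-ene | C=C(Br)CC | starting material
2 | 3-bromoprop-1-ene (allyl bromide) | C=CCBr | starting material
3 | but-1-en-2-ylmagnesium bromide | C=C(CC)[Mg]Br | intermediate
4 | 2-ethylpenta-1,4-diene | C=CCC(=C)CC | intermediate
5 | diethyl[(2S)-2-ethyl-4-methylidenehexyl]alumane | C=C(CC)C[C@H](CC)C[Al](CC)CC | intermediate
6 | (2S)-2-ethyl-4-methylidenehexan-1-ol | C=C(CC)C[C@H](CC)CO | intermediate
7 | (2S)-2-ethyl-4-methylidenehexanal | C=C(CC)C[C@H](CC)C=O | intermediate
8 | (4R,5S)-5-ethyl-7-methylidenenon-1-yn-4-ol | C=C(CC)C[C@H](CC)[C@@H](CC#C)O | intermediate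
9 | (4R,5S)-5-ethyl-7-methylidenenon-1-yn-4-yl methanesulfonate | C=C(CC)C[C@H](CC)[C@@H](CC#C)OS(C)(=O)=O | intermediate
10 | (4R,5S)-5-ethyl-7-hydroperoxy-7-methoxynon-1-yn-4-yl methanesulfonate (both C7 epimers) | CCC(OC)(OO)C[C@H](CC)[C@@H](CC#C)OS(C)(=O)=O | intermediate
11 | (3S,4S)-4,6-diethyl-6-methoxy-3-(prop-2-yn-1-yl)-1,2-dioxane (both C6 epimers) | CCC1(OC)C[C@H](CC)[C@H](CC#C)OO1 | intermediate
12 | 2-[(3S,4S)-4,6-diethyl-6-methoxy-1,2-dioxan-3-yl]acetic acid (both C6 epimers) | CCC1(OC)C[C@H](CC)[C@H](CC(=O)O)OO1 | intermediate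
13 | methyl 2-[(3S,4S)-4,6-diethyl-6-methoxy-1,2-dioxan-3-yl]acetate (both C6 epimers) | CCC1(OC)C[C@H](CC)[C@H](CC(=O)OC)OO1 | intermediate
14 | methyl (E)-but-2-enoate | C/C=C/C(=O)OC | starting material
15 | butylmagnesium bromide | CCCC[Mg]Br | starting material
16 | methyl (3S)-3-methylheptanoate | CCCC[C@H](C)CC(=O)OC | intermediate
17 | (3S)-3-methylheptanal | CCCC[C@H](C)CC=O | intermediate
18 | (4S)-4-methyloct-1-ene | CCCC[C@H](C)CC=C | intermediate
19 | diethyl[(2S,4S)-2-ethyl-4-methyloctyl]alumane | CCCC[C@H](C)C[C@H](CC)C[Al](CC)CC | intermediate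
20 | (2S,4S)-2-ethyl-4-methyloctan-1-ol | CCCC[C@H](C)C[C@H](CC)CO | intermediate
21 | (2S,4S)-2-ethyl-1-iodo-4-methyloctane | CCCC[C@H](C)C[C@H](CC)CI | intermediate
22 | [(2S,4S)-2-ethyl-4-methyloctyl]zinc iodide | CCCC[C@H](C)C[C@H](CC)C[Zn]I | intermediate
23 | methyl 2-[(3S,4S,6S)-4,6-diethyl-6-[(2S,4S)-2-ethyl-4-methyloctyl]-1,2-dioxan-3-yl]acetate | CCCC[C@H](C)C[C@H](CC)C[C@@]1(CC)C[C@H](CC)[C@H](CC(=O)OC)OO1 | target

**Step count**
Total: 14 steps. Longest linear sequence: 9 steps (steps 1–8, then 14); the side-chain branch is 5 steps (9–13) before the union.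

**Three steps most likely to fail**

Step 14 (the proposed new coupling). The Lewis acid could ionise the ring C–O bond instead of the methoxy group, copper or zinc could attack the O–O bond, or axial selectivity could be low. The fallback uses known chemistry only, does not control C6, sets out from 6 and 21 and comes back at 23. Alcohol 6 is protected (NaH, PMBCl) as 4-methoxybenzyl ether F1. OsO4 (cat.)/NaIO4 cleaves the methylidene group to ethyl ketone F2. Iodide 21 and Mg in Et2O give alkylmagnesium iodide F3, which adds to F2 (CeCl3, −78 °C) to give tertiary alcohol F4 as both carbinol epimers. Burgess dehydration gives alkene mixture F5, all isomers of which lead to the same tertiary radical. Mukaiyama–Isayama hydroperoxysilylation [Co(thd)2, thd = 2,2,6,6-tetramethylheptane-3,5-dionate; O2, Et3SiH] gives triethylsilyl peroxide F6, about 1:1 at C6. DDQ frees primary alcohol F7, TEMPO/PhI(OAc)2 gives aldehyde F8, propargylation as in step 4 gives homopropargylic alcohol F9, and MsCl/Et3N gives mesylate F10. TBAF removes the silyl group and the liberated peroxide anion displaces the mesylate with inversion in the same flask, giving alkynyl dioxane F11 after chromatographic removal of its 6R epimer. RuCl3/NaIO4 cleavage to carboxylic acid F12 and TMSCHN2 give 23. About half the material is lost at C6, which is what the new step is meant to avoid.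

Step 7 (peroxide ring closure on a hindered secondary mesylate). Elimination to the enyne or base-induced breakdown of the hydroperoxyketal may compete. The fallback closes the ring by ketalisation at C6 instead of displacement at C3; it sets out from 9 and comes back at 11. Ozonolysis of 9 with reductive work-up (O3, CH2Cl2, −78 °C; Me2S) gives keto mesylate F13. Intermolecular SN2 displacement of the mesylate by hydrogen peroxide (50 % H2O2, KOH, MeOH/H2O, 0 °C) installs the C3 hydroperoxide with inversion; it adds to the ketone as it forms, giving cyclic peroxyhemiketal F14. MeOH with catalytic p-TsOH converts F14 into 11.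

Step 4 (catalytic propargylation of an α-branched, epimerisable aldehyde). Selectivity may be modest and the aldehyde may epimerise during the slow reaction. The fallback replaces catalyst control by an unselective addition plus stereochemical correction; it sets out from 7 and comes back at 8. Zinc-mediated Barbier propargylation (propargyl bromide, Zn, THF/aq. NH4Cl, 0 °C) gives 8 together with its C4 epimer, syn alcohol F15, separable on silica. F15 is recycled by Mitsunobu inversion (4-nitrobenzoic acid, DIAD, PPh3) to inverted 4-nitrobenzoate F16, and methanolysis (K2CO3, MeOH) returns 8.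

**Further compounds**
F1 | step 14 | 1-({[(2S)-2-ethyl-4-methylidenehexyl]oxy}methyl)-4-methoxybenzene | C=C(CC)C[C@H](CC)COCc1ccc(OC)cc1
F2 | step 14 | (5S)-5-{[(4-methoxyphenyl)methoxy]methyl}heptan-3-one | CCC(=O)C[C@H](CC)COCc1ccc(OC)cc1
F3 | step 14 | [(2S,4S)-2-ethyl-4-methyloctyl]magnesium iodide | CCCC[C@H](C)C[C@H](CC)C[Mg]I
F4 | step 14 | (2S,6S,8S)-2,4,6-triethyl-1-[(4-methoxyphenyl)methoxy]-8-methyldodecan-4-ol (both C4 epimers) | CCCC[C@H](C)C[C@H](CC)CC(O)(CC)C[C@H](CC)COCc1ccc(OC)cc1
F5 | step 14 | 1-({[(2S,6S,8S)-2,4,6-triethyl-8-methyldodec-4-en-1-yl]oxy}methyl)-4-methoxybenzene (shown; mixture with its double-bond isomers) | CCCC[C@H](C)C[C@H](CC)C=C(CC)C[C@H](CC)COCc1ccc(OC)cc1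
F6 | step 14 | triethyl({(2S,6S,8S)-2,4,6-triethyl-1-[(4-methoxyphenyl)methoxy]-8-methyldodecan-4-yl}peroxy)silane (both C4 epimers) | CCCC[C@H](C)C[C@H](CC)CC(CC)(OO[Si](CC)(CC)CC)C[C@H](CC)COCc1ccc(OC)cc1
F7 | step 14 | (2S,6S,8S)-2,4,6-triethyl-8-methyl-4-[(triethylsilyl)peroxy]dodecan-1-ol (both C4 epimers) | CCCC[C@H](C)C[C@H](CC)CC(CC)(OO[Si](CC)(CC)CC)C[C@H](CC)CO
F8 | step 14 | (2S,6S,8S)-2,4,6-triethyl-8-methyl-4-[(triethylsilyl)peroxy]dodecanal (both C4 epimers) | CCCC[C@H](C)C[C@H](CC)CC(CC)(OO[Si](CC)(CC)CC)C[C@H](CC)C=O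
F9 | step 14 | (4R,5S,9S,11S)-5,7,9-triethyl-11-methyl-7-[(triethylsilyl)peroxy]pentadec-1-yn-4-ol (both C7 epimers) | CCCC[C@H](C)C[C@H](CC)CC(CC)(OO[Si](CC)(CC)CC)C[C@H](CC)[C@@H](CC#C)O
F10 | step 14 | (4R,5S,9S,11S)-5,7,9-triethyl-11-methyl-7-[(triethylsilyl)peroxy]pentadec-1-yn-4-yl methanesulfonate (both C7 epimers) | CCCC[C@H](C)C[C@H](CC)CC(CC)(OO[Si](CC)(CC)CC)C[C@H](CC)[C@@H](CC#C)OS(C)(=O)=O
F11 | step 14 | (3S,4S,6S)-4,6-diethyl-6-[(2S,4S)-2-ethyl-4-methyloctyl]-3-(prop-2-yn-1-yl)-1,2-dioxane | CCCC[C@H](C)C[C@H](CC)C[C@@]1(CC)C[C@H](CC)[C@H](CC#C)OO1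
F12 | step 14 | 2-[(3S,4S,6S)-4,6-diethyl-6-[(2S,4S)-2-ethyl-4-methyloctyl]-1,2-dioxan-3-yl]acetic acid | CCCC[C@H](C)C[C@H](CC)C[C@@]1(CC)C[C@H](CC)[C@H](CC(=O)O)OO1
F13 | step 7 | (4R,5S)-5-ethyl-7-oxonon-1-yn-4-yl methanesulfonate | CCC(=O)C[C@H](CC)[C@@H](CC#C)OS(C)(=O)=O
F14 | step 7 | (5S,6S)-3,5-diethyl-6-(prop-2-yn-1-yl)-1,2-dioxan-3-ol (both C3 epimers) | CCC1(O)C[C@H](CC)[C@H](CC#C)OO1
F15 | step 4 | (4S,5S)-5-ethyl-7-methylidenenon-1-yn-4-ol | C=C(CC)C[C@H](CC)[C@H](CC#C)O
F16 | step 4 | (4R,5S)-5-ethyl-7-methylidenenon-1-yn-4-yl 4-nitrobenzoate | C=C(CC)C[C@H](CC)[C@@H](CC#C)OC(=O)c1ccc(cc1)[N+](=O)[O-]
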